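The ten-membered carbocycle (C1–C10; C4 = C(CH3)OH, C5 = CH–O-isobutyryl, C6 = lactone CH–O, C9 = C=O) is made by four-carbon ring expansion of a cyclohexane (C6–C7–C8–C9–C10–C1). The step exploits the C6 oxygen and its neighbours C5 and C4: an anionic oxy-Cope rearrangement of a 1,2-dialkenylcyclohexanol joins vinyl terminus C3 to enol-ether terminus C4 while C6–C1 breaks. In one operation it closes the ring, sets C4 from the Z enol-ether geometry through a chair transition state and leaves a C5=C6 enolate, hydroxylated at C5 in the same flask. The cyclohexanol comes from a quinone monoketal (dearomatized 4-methoxyphenol) by asymmetric conjugate addition and substrate-controlled relay.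

Key step: step 11

Remarks.
- Further locants: C7 = ring-fusion CH, C8 = CH–O-(2-methylbutanoyl), C10 = CH(CH3), C1–C3 = CH2, C11/C12/C13 = lactone α-carbon, lactone C=O, exocyclic CH2. With the six-membered ring drawn C6→C7→C8→C9→C10→C1 clockwise, β is up and α is down.
- Assumption: compounds 1, 2, 14 and 25 are taken as commercial.

Step 1
Reactants: 1 4,4-dimethoxycyclohexa-2,5-dien-1-one; 2 (1,3-dioxolan-2-ylmethyl)magnesium bromide
Product: 3 (5R)-5-(1,3-dioxolan-2-ylmethyl)-4,4-dimethoxycyclohex-2-en-1-one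
Conditions: CuBr·SMe2 (5 mol %), (R)-1-[(S)-2-(diphenylphosphino)ferrocenyl]ethyldicyclohexylphosphine (6 mol %; or its antipode, whichever delivers 5R), tBuOMe, −75 °C; aq. NH4Cl
Reagents that add atoms: none
Why: Copper-catalysed asymmetric conjugate addition of a Grignard reagent to a cyclic enone should desymmetrize the dienone, the chiral phosphine–copper complex choosing one of the two enantiotopic faces of either enone and so setting C7.

Step 2
Reactants: 3 (5R)-5-(1,3-dioxolan-2-ylmethyl)-4,4-dimethoxycyclohex-2-en-1-one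
Product: 5 (5R,6R)-5-(1,3-dioxolan-2-ylmethyl)-6-hydroxy-4,4-dimethoxycyclohex-2-en-1-one, via sodium dienolate 4 (not isolated)
Conditions: NaHMDS, THF, −78 °C; then 2-(phenylsulfonyl)-3-phenyloxaziridine, −78 °C; aq. NH4Cl
Reagents that add atoms: 2-(phenylsulfonyl)-3-phenyloxaziridine, O=S(=O)(c1ccccc1)N1OC1c1ccccc1
Why: Davis oxidation of the cross-conjugated enolate (C8–H is the only enolizable position) should place the C8 oxygen anti to the adjacent C7 side chain, giving the 5,6-trans ketol.

Step 3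
Reactants: 5 (5R,6R)-5-(1,3-dioxolan-2-ylmethyl)-6-hydroxy-4,4-dimethoxycyclohex-2-en-1-one
Product: 6 (5R,6R)-6-(benzyloxy)-5-(1,3-dioxolan-2-ylmethyl)-4,4-dimethoxycyclohex-2-en-1-one
Conditions: BnBr, Ag2O, CH2Cl2, rt, dark
Reagents that add atoms: benzyl bromide, BrCc1ccccc1
Why: Silver-oxide-mediated Williamson etherification benzylates the acidic ketol hydroxyl without strong base, so the ketol, the ketal and the acetal should survive and no stereocenter is touched.

Step 4
Reactants: 6 (5R,6R)-6-(benzyloxy)-5-(1,3-dioxolan-2-ylmethyl)-4,4-dimethoxycyclohex-2-en-1-one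
Product: 8 (4S,5R,6R)-5-(benzyloxy)-6-(1,3-dioxolan-2-ylmethyl)-4-hydroxycyclohex-2-en-1-one, via allylic alcohol ketal 7 (not isolated)
Conditions: 2-methyl-CBS-oxazaborolidine [1-methyl-3,3-diphenyltetrahydro-1H,3H-pyrrolo[1,2-c][1,3,2]oxazaborole] (20 mol %; enantiomer chosen for the 1S configuration of 7), catecholborane, toluene, −78 °C; then aq. oxalic acid, THF, 0 °C to rt
Reagents that add atoms: water, O
Why: Corey–Bakshi–Shibata reduction using the chosen catalyst enantiomer, with the alkenyl arm as the large group, should deliver hydride anti to the C8 benzyloxy group (C9–OH cis to it), and mild acid then hydrolyses only the allylic dimethyl ketal, transposing the carbonyl to C6 while the dioxolane stays.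

Step 5
Reactants: 8 (4S,5R,6R)-5-(benzyloxy)-6-(1,3-dioxolan-2-ylmethyl)-4-hydroxycyclohex-2-en-1-one
Product: 9 (4S,5R,6R)-5-(benzyloxy)-4-[(tert-butyldimethylsilyl)oxy]-6-(1,3-dioxolan-2-ylmethyl)cyclohex-2-en-1-one
Conditions: TBSOTf, 2,6-lutidine, CH2Cl2, −78 °C
Reagents that add atoms: tert-butyldimethylsilyl triflate, CC(C)(C)[Si](C)(C)OS(=O)(=O)C(F)(F)F
Why: Silylation of the hindered secondary alcohol under non-nucleophilic base conditions avoids β-elimination and installs the C9 group that later steers the cuprate.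

Step 6
Reactants: 9 (4S,5R,6R)-5-(benzyloxy)-4-[(tert-butyldimethylsilyl)oxy]-6-(1,3-dioxolan-2-ylmethyl)cyclohex-2-en-1-one
Product: 10 (4S,5R,6R)-5-(benzyloxy)-4-[(tert-butyldimethylsilyl)oxy]-6-(1,3-dioxolan-2-ylmethyl)-2-iodocyclohex-2-en-1-one
Conditions: I2, pyridine, CH2Cl2, 0 °C to rt
Reagents that add atoms: iodine, II
Why: Pyridine-mediated α-iodination of a cyclic enone (conjugate addition of pyridine, iodination of the enolate, elimination) should functionalize only C1.

Step 7
Reactants: 10 (4S,5R,6R)-5-(benzyloxy)-4-[(tert-butyldimethylsilyl)oxy]-6-(1,3-dioxolan-2-ylmethyl)-2-iodocyclohex-2-en-1-one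
Product: 11 (4S,5R,6R)-5-(benzyloxy)-4-[(tert-butyldimethylsilyl)oxy]-6-(1,3-dioxolan-2-ylmethyl)-2-ethenylcyclohex-2-en-1-one
Conditions: tributyl(vinyl)stannane, Pd2(dba)3 (2.5 mol %), AsPh3, CuI, NMP, rt; used at once
Reagents that add atoms: tributyl(vinyl)stannane, C=C[Sn](CCCC)(CCCC)CCCC
Why: Stille coupling of an α-iodoenone proceeds at room temperature under neutral conditions, which the β-alkoxy ketone should tolerate.

Step 8
Reactants: 11 (4S,5R,6R)-5-(benzyloxy)-4-[(tert-butyldimethylsilyl)oxy]-6-(1,3-dioxolan-2-ylmethyl)-2-ethenylcyclohex-2-en-1-one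
Product: 13 (2S,3R,4S,5R,6R)-5-(benzyloxy)-4-[(tert-butyldimethylsilyl)oxy]-6-(1,3-dioxolan-2-ylmethyl)-2-ethenyl-3-methylcyclohexan-1-one, via lithium dienolate 12 (not isolated)
Conditions: Me2CuLi (from MeLi and CuI), Et2O, −78 °C; then sat. aq. NH4Cl at −78 °C
Reagents that add atoms: lithium dimethylcuprate, [Li+].C[Cu-]C
Why: Gilman 1,4-addition should put the methyl on C10 anti to the pseudoaxial C9 silyloxy and the C8 benzyloxy groups, and kinetic protonation of the dienolate at C1 from the face opposite the axial C10 methyl should give the cis C1/C10 ketone, which is also the isomer with the vinyl group equatorial.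

Step 9
Reactants: 14 benzyl isopropenyl ether
Product: 16 (Z)-{[(1-bromoprop-1-en-2-yl)oxy]methyl}benzene, via dibromide 15 (not isolated)
Conditions: Br2, CH2Cl2, −78 °C; then DBU, −78 to 0 °C; distillation
Reagents that add atoms: bromine, BrBr
Why: Bromine addition to the enol ether and base-induced loss of HBr through the more acidic CH2Br proton is the standard route to 1-bromo-2-alkoxyalkenes, and the isomer with Br cis to oxygen is expected to predominate and is purified.

Step 10
Reactants: 13 (2S,3R,4S,5R,6R)-5-(benzyloxy)-4-[(tert-butyldimethylsilyl)oxy]-6-(1,3-dioxolan-2-ylmethyl)-2-ethenyl-3-methylcyclohexan-1-one; 16 (Z)-{[(1-bromoprop-1-en-2-yl)oxy]methyl}benzene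
Product: 19 1-[(Z)-2-(benzyloxy)prop-1-en-1-yl]-5-(benzyloxy)-4-[(tert-butyldimethylsilyl)oxy]-6-(1,3-dioxolan-2-ylmethyl)-2-ethenyl-3-methylcyclohexan-1-ol (alkenyl trans to ethenyl), via alkenyllithium 17 (not isolated), via alkenylcerium dichloride 18 (not isolated)
Conditions: 16, tBuLi (2 equiv), Et2O, −78 °C; CeCl3, THF, −78 °C; then 13, −78 °C; aq. NH4Cl
Reagents that add atoms: none
Why: Bromine–lithium exchange with retention gives the chelated cis-β-alkoxyvinyllithium, the organocerium reagent adds without enolizing the α-vinyl ketone, and equatorial attack on the β face (axial attack on the α face is blocked by the axial C10 methyl) should give the axial C6 alcohol with the alkenyl group equatorial and trans to the vinyl group.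

Step 11
Reactants: 19 1-[(Z)-2-(benzyloxy)prop-1-en-1-yl]-5-(benzyloxy)-4-[(tert-butyldimethylsilyl)oxy]-6-(1,3-dioxolan-2-ylmethyl)-2-ethenyl-3-methylcyclohexan-1-ol
Product: 22 (1E)-4,8-bis(benzyloxy)-9-[(tert-butyldimethylsilyl)oxy]-7-(1,3-dioxolan-2-ylmethyl)-5-hydroxy-4,10-dimethylcyclodec-1-en-6-one (locants of the remark), via potassium alkoxide 20 (not isolated), via potassium enolate 21 (not isolated)
Conditions: KH, 18-crown-6, THF, 0 °C to rt; then −78 °C, 2-(phenylsulfonyl)-3-phenyloxaziridine; aq. NH4Cl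
Reagents that add atoms: 2-(phenylsulfonyl)-3-phenyloxaziridine, O=S(=O)(c1ccccc1)N1OC1c1ccccc1
Why: KH/18-crown-6 gives the free alkoxide 20, in which C6–C1 breaks while C3–C4 forms in a concerted [3,3] sigmatropic shift through a chair transition state with both alkenyl groups equatorial on the cyclohexane chair and the alkoxide axial; the closest known reaction type is the anionic oxy-Cope ring expansion of trans-1,2-divinylcyclohexanols to cyclodec-5-enones, followed here by Davis hydroxylation of the regiodefined enolate. The ten-membered carbocycle is closed by four-atom ring expansion, the new bond being made inside the six-membered pericyclic array, so no exo or endo descriptor applies. C4 is set by the Z enol-ether geometry relayed through the chair (benzyloxy pseudoaxial, methyl pseudoequatorial) from the fixed C6 and C1 centres, and the equatorial ring bonds at C1 and C6 give the E C1=C2 alkene and a C5=C6 enolate 21 in which the ring carbons C7 and C4 are trans. C5 is set when the oxaziridine attacks the outer face of this enolate in the crossed conformation inherited from the chair, the inner face being covered by the C1=C2 bridge. The step needs this shift to outrun other sigmatropic or fragmentation paths and the chair to beat the boat: the only 1,5-diene present is C4=C5–C6–C1–C2=C3 because the C7 side chain is saturated at C11, the alkoxy groups at C8 and C9 are poor leaving groups, and the trans-diequatorial alkenyl groups fix the chair. Enolate formation makes the expansion irreversible, and loss of benzyloxide from C4 of enolate 21 should be held back because the C4–O bond lies close to the nodal plane of the enolate π system in the conformation the chair delivers and the enolate is trapped at −78 °C.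

Step 12
Reactants: 22 (1E)-4,8-bis(benzyloxy)-9-[(tert-butyldimethylsilyl)oxy]-7-(1,3-dioxolan-2-ylmethyl)-5-hydroxy-4,10-dimethylcyclodec-1-en-6-one
Product: 23 5-O-isobutyryl derivative of 22
Conditions: isobutyryl chloride, pyridine, 4-(dimethylamino)pyridine (DMAP, cat.), CH2Cl2, 0 °C
Reagents that add atoms: isobutyryl chloride, CC(C)C(=O)Cl
Why: Nucleophile-catalysed acylation of the only free hydroxyl (the C5 ketol OH) under mild conditions should not epimerize C5 or eliminate the C8 ether.

Step 13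
Reactants: 23 5-O-isobutyryl derivative of 22
Product: 24 9-[(tert-butyldimethylsilyl)oxy]-7-(1,3-dioxolan-2-ylmethyl)-4,8-dihydroxy-4,10-dimethyl-6-oxocyclodecan-5-yl isobutyrate
Conditions: H2 (1–3 atm), Pd(OH)2/C, EtOAc, rt
Reagents that add atoms: none
Why: Heterogeneous hydrogenation should saturate the strained E C1=C2 alkene and hydrogenolyse the C4 and C8 benzyl ethers in one operation, leaving ketone, ester, silyl ether and acetal intact.

Step 14
Reactants: 24 9-[(tert-butyldimethylsilyl)oxy]-7-(1,3-dioxolan-2-ylmethyl)-4,8-dihydroxy-4,10-dimethyl-6-oxocyclodecan-5-yl isobutyrate; 25 (R)-2-methylbutanoic acid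
Product: 26 8-O-[(R)-2-methylbutanoyl] derivative of 24
Conditions: EDC·HCl, 4-(dimethylamino)pyridine (DMAP, cat.), CH2Cl2, 0 °C to rt
Reagents that add atoms: none
Why: Steglich esterification acylates the secondary C8 hydroxyl while the tertiary C4 hydroxyl stays free, and catalytic DMAP at low temperature should keep the α-stereocenter of the acid and avoid β-elimination.

Step 15
Reactants: 26 8-O-[(R)-2-methylbutanoyl] derivative of 24
Product: 27 6-alcohol: 9-[(tert-butyldimethylsilyl)oxy]-7-(1,3-dioxolan-2-ylmethyl)-4,6-dihydroxy-4,10-dimethyl-8-{[(R)-2-methylbutanoyl]oxy}cyclodecan-5-yl isobutyrate (C6 as in the target)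
Conditions: NaBH4, CeCl3·7H2O, MeOH, −78 °C; AcOH quench at −78 °C
Reagents that add atoms: none
Why: Luche-type reduction under polar Felkin–Anh control (C5 acyloxy group antiperiplanar to the incoming hydride, ring carbons C4 and C7 anti) should give the 5,6-syn alcohol, and the cold non-basic quench suppresses acyl migration.

Step 16
Reactants: 27 6-alcohol
Product: 28 6,12-lactol (mixture of C12 anomers)
Conditions: pyridinium p-toluenesulfonate (PPTS), acetone/H2O, 45 °C
Reagents that add atoms: water, O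
Why: Acid-catalysed acetal hydrolysis releases the C12 aldehyde, which is captured by the C6 hydroxyl as the five-membered lactol; C8 is acylated and C9 silylated, so only the 6,12 ring can form.

Step 17
Reactants: 28 6,12-lactol
Product: 29 α-methylene lactol (mixture of C12 anomers)
Conditions: N,N-dimethylmethyleneiminium iodide, Et3N, CH2Cl2, rt
Reagents that add atoms: N,N-dimethylmethyleneiminium iodide (Eschenmoser's salt), C=[N+](C)C.[I-]
Why: Mannich reaction of the open-chain aldehyde tautomer followed by loss of dimethylamine installs C13 as the exocyclic methylene without strong base, so both esters survive.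

Step 18
Reactants: 29 α-methylene lactol
Product: 30 9-O-TBS ether of the 9-hydroxy lactone (target with C9 as CH–OTBS)
Conditions: 2,2,6,6-tetramethylpiperidin-1-oxyl (TEMPO, cat.), PhI(OAc)2, CH2Cl2, rt
Reagents that add atoms: none
Why: Oxoammonium-mediated oxidation converts the lactol into the α-methylene-γ-lactone; the tertiary C4 alcohol cannot be oxidized and C9 is protected.

Step 19
Reactants: 30 9-O-TBS ether
Product: 31 9-hydroxy lactone (target with C9 as CH–OH)
Conditions: HF·pyridine, pyridine, THF, 0 °C to rt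
Reagents that add atoms: none
Why: Buffered fluoride desilylation removes the secondary silyl ether without touching the esters or the Michael acceptor.

Step 20
Reactants: 31 9-hydroxy lactone
Product: 32 CNP0071420.1
Conditions: Dess–Martin periodinane, NaHCO3, CH2Cl2, 0 °C to rt
Reagents that add atoms: none
Why: Dess–Martin oxidation under buffered neutral conditions gives the C9 ketone without epimerizing the flanking C8 and C10 centres or disturbing the tertiary alcohol.

Compound list
1 | 4,4-dimethoxycyclohexa-2,5-dien-1-one | O=C1C=CC(OC)(OC)C=C1 | starting material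
2 | (1,3-dioxolan-2-ylmethyl)magnesium bromide | Br[Mg]CC1OCCO1 | starting material
3 | (5R)-5-(1,3-dioxolan-2-ylmethyl)-4,4-dimethoxycyclohex-2-en-1-one | O=C1C=CC(OC)(OC)[C@H](CC2OCCO2)C1 | intermediate
4 | sodium dienolate of 3 (enolate across C8=C9) | [Na+].[O-]C1=C[C@@H](CC2OCCO2)C(OC)(OC)C=C1 | intermediate
5 | (5R,6R)-5-(1,3-dioxolan-2-ylmethyl)-6-hydroxy-4,4-dimethoxycyclohex-2-en-1-one | O=C1C=CC(OC)(OC)[C@H](CC2OCCO2)[C@H]1O | intermediate
6 | (5R,6R)-6-(benzyloxy)-5-(1,3-dioxolan-2-ylmethyl)-4,4-dimethoxycyclohex-2-en-1-one | O=C1C=CC(OC)(OC)[C@H](CC2OCCO2)[C@H]1OCc3ccccc3 | intermediate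
7 | (1S,5R,6R)-6-(benzyloxy)-5-(1,3-dioxolan-2-ylmethyl)-4,4-dimethoxycyclohex-2-en-1-ol | COC1(OC)[C@H](CC2OCCO2)[C@@H](OCc3ccccc3)[C@@H](O)C=C1 | intermediate
8 | (4S,5R,6R)-5-(benzyloxy)-6-(1,3-dioxolan-2-ylmethyl)-4-hydroxycyclohex-2-en-1-one | O=C1[C@H](CC2OCCO2)[C@@H](OCc3ccccc3)[C@@H](O)C=C1 | intermediate
9 | (4S,5R,6R)-5-(benzyloxy)-4-[(tert-butyldimethylsilyl)oxy]-6-(1,3-dioxolan-2-ylmethyl)cyclohex-2-en-1-one | O=C1[C@H](CC2OCCO2)[C@@H](OCc3ccccc3)[C@@H](O[Si](C)(C)C(C)(C)C)C=C1 | intermediate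
10 | (4S,5R,6R)-5-(benzyloxy)-4-[(tert-butyldimethylsilyl)oxy]-6-(1,3-dioxolan-2-ylmethyl)-2-iodocyclohex-2-en-1-one | O=C1[C@H](CC2OCCO2)[C@@H](OCc3ccccc3)[C@@H](O[Si](C)(C)C(C)(C)C)C=C1I | intermediate
11 | (4S,5R,6R)-5-(benzyloxy)-4-[(tert-butyldimethylsilyl)oxy]-6-(1,3-dioxolan-2-ylmethyl)-2-ethenylcyclohex-2-en-1-one | O=C1[C@H](CC2OCCO2)[C@@H](OCc3ccccc3)[C@@H](O[Si](C)(C)C(C)(C)C)C=C1C=C | intermediate
12 | lithium dienolate from methyl addition to 11 | [Li+].[O-]C=1[C@H](CC2OCCO2)[C@@H](OCc3ccccc3)[C@@H](O[Si](C)(C)C(C)(C)C)[C@H](C)C=1C=C | intermediate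
13 | (2S,3R,4S,5R,6R)-5-(benzyloxy)-4-[(tert-butyldimethylsilyl)oxy]-6-(1,3-dioxolan-2-ylmethyl)-2-ethenyl-3-methylcyclohexan-1-one | O=C1[C@H](CC2OCCO2)[C@@H](OCc3ccccc3)[C@@H](O[Si](C)(C)C(C)(C)C)[C@H](C)[C@@H]1C=C | intermediate
14 | benzyl isopropenyl ether | C=C(C)OCc1ccccc1 | starting material
15 | [(1,2-dibromopropan-2-yl)oxy]methylbenzene (racemic) | BrCC(C)(Br)OCc1ccccc1 | intermediate
16 | (Z)-{[(1-bromoprop-1-en-2-yl)oxy]methyl}benzene | Br/C=C(/C)OCc1ccccc1 | intermediate
17 | (Z)-[2-(benzyloxy)prop-1-en-1-yl]lithium | [Li]/C=C(/C)OCc1ccccc1 | intermediate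
18 | (Z)-[2-(benzyloxy)prop-1-en-1-yl]cerium dichloride | Cl[Ce](Cl)/C=C(/C)OCc1ccccc1 | intermediate
19 | 1-[(Z)-2-(benzyloxy)prop-1-en-1-yl]-5-(benzyloxy)-4-[(tert-butyldimethylsilyl)oxy]-6-(1,3-dioxolan-2-ylmethyl)-2-ethenyl-3-methylcyclohexan-1-ol (ring centres as in 13; alkenyl trans to ethenyl, OH axial) | O[C@]1(/C=C(/C)OCc2ccccc2)[C@H](CC3OCCO3)[C@@H](OCc4ccccc4)[C@@H](O[Si](C)(C)C(C)(C)C)[C@H](C)[C@@H]1C=C | intermediate
20 | potassium alkoxide of 19 | [K+].[O-][C@]1(/C=C(/C)OCc2ccccc2)[C@H](CC3OCCO3)[C@@H](OCc4ccccc4)[C@@H](O[Si](C)(C)C(C)(C)C)[C@H](C)[C@@H]1C=C | intermediate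
21 | potassium C5=C6 enolate of the ring-expanded (1E)-cyclodecenone | [K+].[O-]/C1=C\[C@@](C)(OCc2ccccc2)C/C=C/[C@@H](C)[C@H](O[Si](C)(C)C(C)(C)C)[C@H](OCc3ccccc3)[C@H]1CC4OCCO4 | intermediate
22 | (1E)-4,8-bis(benzyloxy)-9-[(tert-butyldimethylsilyl)oxy]-7-(1,3-dioxolan-2-ylmethyl)-5-hydroxy-4,10-dimethylcyclodec-1-en-6-one (locants of the remark; C4, C5, C7, C8, C10 as in the target; C9–O cis to C8–O) | O=C1[C@H](CC2OCCO2)[C@@H](OCc3ccccc3)[C@@H](O[Si](C)(C)C(C)(C)C)[C@H](C)/C=C/C[C@](C)(OCc4ccccc4)[C@@H]1O | intermediate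
23 | 5-O-isobutyryl derivative of 22 | O=C1[C@H](CC2OCCO2)[C@@H](OCc3ccccc3)[C@@H](O[Si](C)(C)C(C)(C)C)[C@H](C)/C=C/C[C@](C)(OCc4ccccc4)[C@@H]1OC(=O)C(C)C | intermediate
24 | 9-[(tert-butyldimethylsilyl)oxy]-7-(1,3-dioxolan-2-ylmethyl)-4,8-dihydroxy-4,10-dimethyl-6-oxocyclodecan-5-yl isobutyrate | O=C1[C@H](CC2OCCO2)[C@@H](O)[C@@H](O[Si](C)(C)C(C)(C)C)[C@H](C)CCC[C@](C)(O)[C@@H]1OC(=O)C(C)C | intermediate
25 | (R)-2-methylbutanoic acid | CC[C@@H](C)C(=O)O | starting material
26 | 8-O-[(R)-2-methylbutanoyl] derivative of 24 | O=C1[C@H](CC2OCCO2)[C@@H](OC(=O)[C@H](C)CC)[C@@H](O[Si](C)(C)C(C)(C)C)[C@H](C)CCC[C@](C)(O)[C@@H]1OC(=O)C(C)C | intermediate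
27 | 6-alcohol from 26 (C6 as in the target) | O[C@H]1[C@H](CC2OCCO2)[C@@H](OC(=O)[C@H](C)CC)[C@@H](O[Si](C)(C)C(C)(C)C)[C@H](C)CCC[C@](C)(O)[C@@H]1OC(=O)C(C)C | intermediate
28 | 6,12-lactol (C12 anomers) | OC1O[C@H]2[C@H](C1)[C@@H](OC(=O)[C@H](C)CC)[C@@H](O[Si](C)(C)C(C)(C)C)[C@H](C)CCC[C@](C)(O)[C@@H]2OC(=O)C(C)C | intermediate
29 | α-methylene 6,12-lactol (C12 anomers) | OC1O[C@H]2[C@H](C1=C)[C@@H](OC(=O)[C@H](C)CC)[C@@H](O[Si](C)(C)C(C)(C)C)[C@H](C)CCC[C@](C)(O)[C@@H]2OC(=O)C(C)C | intermediate
30 | 9-O-TBS ether of the 9-hydroxy lactone | C=C1C(=O)O[C@H]2[C@H]1[C@@H](OC(=O)[C@H](C)CC)[C@@H](O[Si](C)(C)C(C)(C)C)[C@H](C)CCC[C@](C)(O)[C@@H]2OC(=O)C(C)C | intermediate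
31 | 9-hydroxy lactone | C=C1C(=O)O[C@H]2[C@H]1[C@@H](OC(=O)[C@H](C)CC)[C@@H](O)[C@H](C)CCC[C@](C)(O)[C@@H]2OC(=O)C(C)C | intermediate
32 | CNP0071420.1 | C=C1C(=O)O[C@H]2[C@H]1[C@@H](OC(=O)[C@H](C)CC)C(=O)[C@H](C)CCC[C@](C)(O)[C@@H]2OC(=O)C(C)C | target

Count. Total: 20 steps. Longest linear sequence: 19 steps (steps 1–8 and 10–20; step 9 prepares the alkenyl bromide 16).

Steps most likely to fail

Risk 1: step 11, the key step. The ten-membered enolate may relax to a second ring conformer before it is trapped, so that the oxaziridine enters on the other face and C5 comes out inverted. Fallback for step 11: setting out from 19, the same operation would then deliver the C5-epimeric ketol F4 as the main product. Triflation of its C5 hydroxyl (Tf2O, pyridine, CH2Cl2, −20 °C) would give the α-keto triflate F5 as an isolable intermediate. Displacement with cesium isobutyrate (18-crown-6, toluene, rt) would then invert C5 in an SN2 reaction that the adjacent carbonyl group accelerates; this type of inversion is established for α-hydroxy carbonyl compounds that carry a neighbouring quaternary carbon. The fallback comes back to the route at 23.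

Risk 2: step 1. The acetal-bearing, chelating Grignard reagent may transfer sluggishly or with poor enantiofacial discrimination under copper–phosphine catalysis. Fallback for step 1: setting out from 1 and 2, a ligand-free copper-catalysed addition (CuBr·SMe2 cat., THF, −78 °C; aq. NH4Cl) would give the racemic enone F1 in place of 3. Hydroxylation as in step 2 would give the racemic trans ketol F2 in the same way. A lipase-catalysed acylation (immobilized Candida antarctica lipase B, vinyl acetate, tBuOMe, rt; the lipase is chosen by screening so that the unwanted enantiomer reacts) would convert that enantiomer into the acetate F3 and leave 5 unreacted. After chromatographic separation the fallback comes back to the route at 5.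

Risk 3: step 15. In the flexible cyclodecanone the hydride may be delivered to the other face of C6, because the ring conformation, and not the local Felkin–Anh preference, can decide the outcome. Fallback for step 15: setting out from 26, the reduction would then give the C6-epimeric alcohol F6 as the main product. Mitsunobu inversion with chloroacetic acid (PPh3, DIAD, toluene, 0 °C to rt) would give the inverted 6-O-chloroacetate F7 with C6 as in the target. Thiourea (NaHCO3, EtOH, 50 °C) would then remove the chloroacetyl group while the isobutyrate and the 2-methylbutanoate stay. The fallback comes back to the route at 27.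

Further compounds
F1 | step 1 | racemic enone, (5RS)-5-(1,3-dioxolan-2-ylmethyl)-4,4-dimethoxycyclohex-2-en-1-one | O=C1C=CC(OC)(OC)[C@H](CC2OCCO2)C1.O=C1C=CC(OC)(OC)[C@@H](CC2OCCO2)C1
F2 | step 1 | racemic trans ketol, (5RS,6RS)-5-(1,3-dioxolan-2-ylmethyl)-6-hydroxy-4,4-dimethoxycyclohex-2-en-1-one | O=C1C=CC(OC)(OC)[C@H](CC2OCCO2)[C@H]1O.O=C1C=CC(OC)(OC)[C@@H](CC2OCCO2)[C@@H]1O
F3 | step 1 | acetate of ent-5, (5S,6S)-6-acetoxy-5-(1,3-dioxolan-2-ylmethyl)-4,4-dimethoxycyclohex-2-en-1-one | O=C1C=CC(OC)(OC)[C@@H](CC2OCCO2)[C@@H]1OC(C)=O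
F4 | step 11 | C5-epimeric ketol (C5 epimer of 22) | O=C1[C@H](CC2OCCO2)[C@@H](OCc3ccccc3)[C@@H](O[Si](C)(C)C(C)(C)C)[C@H](C)/C=C/C[C@](C)(OCc4ccccc4)[C@H]1O
F5 | step 11 | α-keto triflate (5-O-triflate of F4) | O=C1[C@H](CC2OCCO2)[C@@H](OCc3ccccc3)[C@@H](O[Si](C)(C)C(C)(C)C)[C@H](C)/C=C/C[C@](C)(OCc4ccccc4)[C@H]1OS(=O)(=O)C(F)(F)F
F6 | step 15 | C6-epimeric alcohol (C6 epimer of 27) | O[C@@H]1[C@H](CC2OCCO2)[C@@H](OC(=O)[C@H](C)CC)[C@@H](O[Si](C)(C)C(C)(C)C)[C@H](C)CCC[C@](C)(O)[C@@H]1OC(=O)C(C)C
F7 | step 15 | 6-O-chloroacetate of 27 | ClCC(=O)O[C@H]1[C@H](CC2OCCO2)[C@@H](OC(=O)[C@H](C)CC)[C@@H](O[Si](C)(C)C(C)(C)C)[C@H](C)CCC[C@](C)(O)[C@@H]1OC(=O)C(C)C
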